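**Retrosynthetic overview**

- Feature: in the central benzene ring A, C1 bears the exocyclic carbon C7, C2 an aryl group, C3 and C4 are CH, C5 bears CH2OH and C6 the alkynyl carbon. Four contiguous carbon substituents beside two adjacent CH positions are the footprint of two tethered internal alkynes plus acetylene.
- Selaginellin 22 <= acid-induced global deprotection and dehydration of triaryl carbinol 20 <= diaryl ketone 18 + aryllithium 19 (last C7–aryl bond).
- 18 <= oxidation and Sonogashira arylation of ethynyl benzhydrol 14 <= Ohira–Bestmann homologation of lactol 12 <= phthalide 11. The lactone carbonyl becomes the alkyne carbon on C6 and the lactone CH(aryl) becomes C7.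
- 11 <= RhCl(PPh3)3-catalysed [2+2+2] cycloaddition of the ester-tethered 1,6-diyne 9 with acetylene 10. The lactone ring and ring A close in the same step (bonds C6–C1, C2–C3 and C4–C5); the four outer aryl rings are bought.
- 9 <= Steglich ester of propargylic alcohol 5 (acetylide of 3 + aldehyde 2) with silyloxybutynoic acid 8; aryl iodide 16 is used twice in the endgame.

Key step: step 6

Remark: the target has no stereocentre; compounds 5, 9, 11, 13, 14 and 17 are racemates (one enantiomer drawn), and lactol 12 is a mixture of epimers at the hemiacetal carbon.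

**Route**

Step 1
Reactants: 1 4-hydroxybenzaldehyde
Product: 2 4-(methoxymethoxy)benzaldehyde
Conditions: MOMCl, iPr2NEt, CH2Cl2, 0 °C to rt
Reagents that add atoms: chloromethyl methyl ether (MOMCl), COCCl
Why: Williamson-type O-alkylation of the phenol by the α-chloro ether gives a MOM acetal that should survive organolithiums, hydride and base and is cleaved by acid at the end.

Step 2
Reactants: 2 4-(methoxymethoxy)benzaldehyde
Product: 3 1-ethynyl-4-(methoxymethoxy)benzene
Conditions: dimethyl (1-diazo-2-oxopropyl)phosphonate, K2CO3, MeOH, 0 °C to rt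
Reagents that add atoms: dimethyl (1-diazo-2-oxopropyl)phosphonate, CC(=O)C(=[N+]=[N-])P(=O)(OC)OC
Why: Seyferth–Gilbert homologation in its Ohira–Bestmann form, in which the diazomethylphosphonate anion released by methanolysis olefinates the aryl aldehyde and the diazoalkene loses dinitrogen with a 1,2-hydride shift to give the terminal alkyne.

Step 3
Reactants: 3 1-ethynyl-4-(methoxymethoxy)benzene; 2 4-(methoxymethoxy)benzaldehyde
Product: 5 (±)-1,3-bis[4-(methoxymethoxy)phenyl]prop-2-yn-1-ol, via lithium arylacetylide 4 (not isolated)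
Conditions: n-BuLi, THF, −78 °C; then 2, −78 to 0 °C; then H2O
Reagents that add atoms: none
Why: 1,2-addition of a lithium acetylide to a non-enolisable aldehyde; the carbinol stereocentre forms without control as a racemate, which is acceptable because it becomes a ketone at step 11.

Step 4
Reactants: 6 tert-butyldimethyl(prop-2-yn-1-yloxy)silane
Product: 8 4-[(tert-butyldimethylsilyl)oxy]but-2-ynoic acid, via lithium silyloxypropynide 7 (not isolated)
Conditions: n-BuLi, THF, −78 °C; then CO2 (g), −78 to 0 °C; then cold 1 M HCl to pH 3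
Reagents that add atoms: carbon dioxide, O=C=O
Why: carboxylation of a lithium acetylide with CO2, with a brief cold acidification that the primary silyl ether should tolerate.

Step 5
Reactants: 5 (±)-1,3-bis[4-(methoxymethoxy)phenyl]prop-2-yn-1-ol; 8 4-[(tert-butyldimethylsilyl)oxy]but-2-ynoic acid
Product: 9 (±)-1,3-bis[4-(methoxymethoxy)phenyl]prop-2-yn-1-yl 4-[(tert-butyldimethylsilyl)oxy]but-2-ynoate
Conditions: DCC, DMAP (10 mol%), CH2Cl2, −20 to 0 °C; chromatography on Et3N-treated silica
Reagents that add atoms: none
Why: Steglich esterification acylates at oxygen, so the carbinol carbon is untouched, while low temperature and little DMAP limit conjugate addition to the ynoate and ionisation of the benzylic propargylic ester.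

Step 6
Reactants: 9 (±)-1,3-bis[4-(methoxymethoxy)phenyl]prop-2-yn-1-yl 4-[(tert-butyldimethylsilyl)oxy]but-2-ynoate; 10 acetylene
Product: 11 (±)-7-[(tert-butyldimethylsilyloxy)methyl]-3,4-bis[4-(methoxymethoxy)phenyl]isobenzofuran-1(3H)-one
Conditions: RhCl(PPh3)3 (10 mol%), 10 (1 atm, saturated solution), toluene, 60 °C, slow addition of 9
Reagents that add atoms: none
Why: Oxidative coupling of the two tethered alkynes on monovalent rhodium should give a bicyclic rhodacyclopentadiene, in which the C6–C1 bond is made and the five-membered lactone is closed as the tether ring by C–C bond formation between the two inner alkyne carbons; coordination and insertion of acetylene followed by reductive elimination then forms C2–C3 and C4–C5 and closes the six-membered ring A directly as a benzene ring. The closest known reaction type is the RhCl(PPh3)3-catalysed crossed [2+2+2] cycloaddition of ester-tethered 1,6-diynes with alkynes, which gives phthalides. No stereocentre is created; the carbinol centre of 9 is a spectator, stays racemic and is erased at step 11. Regiochemistry is not in question, because the tether places the aryl group on C2, the carbinol carbon on C1, the lactone carbonyl on C6 and the silyloxymethyl group on C5, and acetylene is symmetric. The step needs chemoselectivity for cross-cyclotrimerisation over self-coupling of 9, which the saturated acetylene solution, the slow addition of 9 and the intramolecular nature of the first C–C bond formation should secure; warming helps the ester reach the s-cis conformer that this first cyclisation requires.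

Step 7
Reactants: 11 (±)-7-[(tert-butyldimethylsilyloxy)methyl]-3,4-bis[4-(methoxymethoxy)phenyl]isobenzofuran-1(3H)-one
Product: 12 7-[(tert-butyldimethylsilyloxy)methyl]-3,4-bis[4-(methoxymethoxy)phenyl]-1,3-dihydroisobenzofuran-1-ol
Conditions: DIBAL-H (1.1 equiv), CH2Cl2, −78 °C; then aq. KNaC4H4O6 (potassium sodium tartrate)
Reagents that add atoms: none
Why: partial reduction of a lactone to the lactol, the aluminium hemiacetal being stable at −78 °C; the hemiacetal centre forms as an epimeric mixture that is of no consequence because it is consumed in step 8.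

Step 8
Reactants: 12 7-[(tert-butyldimethylsilyloxy)methyl]-3,4-bis[4-(methoxymethoxy)phenyl]-1,3-dihydroisobenzofuran-1-ol
Product: 14 (±)-{3-[(tert-butyldimethylsilyloxy)methyl]-2-ethynyl-6-[4-(methoxymethoxy)phenyl]phenyl}[4-(methoxymethoxy)phenyl]methanol, via ring-opened hydroxy aldehyde 13 (not isolated)
Conditions: dimethyl (1-diazo-2-oxopropyl)phosphonate (2.5 equiv), K2CO3, MeOH/THF, 0 °C to rt
Reagents that add atoms: dimethyl (1-diazo-2-oxopropyl)phosphonate, CC(=O)C(=[N+]=[N-])P(=O)(OC)OC
Why: Ohira–Bestmann homologation of a lactol through its open hydroxy aldehyde tautomer turns the former lactone carbon into the ethynyl group on C6 and frees the benzhydrol at C7.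

Step 9
Reactants: 15 4-iodophenol
Product: 16 1-iodo-4-(methoxymethoxy)benzene
Conditions: MOMCl, iPr2NEt, CH2Cl2, 0 °C to rt
Reagents that add atoms: chloromethyl methyl ether (MOMCl), COCCl
Why: the same Williamson-type MOM protection as in step 1, giving one aryl iodide that serves both the Sonogashira coupling and the aryllithium addition.

Step 10
Reactants: 14 (±)-{3-[(tert-butyldimethylsilyloxy)methyl]-2-ethynyl-6-[4-(methoxymethoxy)phenyl]phenyl}[4-(methoxymethoxy)phenyl]methanol; 16 1-iodo-4-(methoxymethoxy)benzene
Product: 17 (±)-{3-[(tert-butyldimethylsilyloxy)methyl]-6-[4-(methoxymethoxy)phenyl]-2-{[4-(methoxymethoxy)phenyl]ethynyl}phenyl}[4-(methoxymethoxy)phenyl]methanol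
Conditions: PdCl2(PPh3)2 (3 mol%), CuI (5 mol%), Et3N, THF, degassed, rt
Reagents that add atoms: none
Why: Sonogashira coupling of a terminal arylacetylene with an aryl iodide proceeds at room temperature, where the free benzhydrol should not yet add to the alkyne.

Step 11
Reactants: 17 (±)-{3-[(tert-butyldimethylsilyloxy)methyl]-6-[4-(methoxymethoxy)phenyl]-2-{[4-(methoxymethoxy)phenyl]ethynyl}phenyl}[4-(methoxymethoxy)phenyl]methanol
Product: 18 {3-[(tert-butyldimethylsilyloxy)methyl]-6-[4-(methoxymethoxy)phenyl]-2-{[4-(methoxymethoxy)phenyl]ethynyl}phenyl}[4-(methoxymethoxy)phenyl]methanone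
Conditions: Dess–Martin periodinane, CH2Cl2, 0 °C to rt
Reagents that add atoms: none
Why: Dess–Martin oxidation of a hindered diaryl carbinol to the diaryl ketone under near-neutral conditions that leave the alkyne, the acetals and the silyl ether alone, and it removes the only stereocentre of the route.

Step 12
Reactants: 16 1-iodo-4-(methoxymethoxy)benzene; 18 {3-[(tert-butyldimethylsilyloxy)methyl]-6-[4-(methoxymethoxy)phenyl]-2-{[4-(methoxymethoxy)phenyl]ethynyl}phenyl}[4-(methoxymethoxy)phenyl]methanone
Product: 20 {3-[(tert-butyldimethylsilyloxy)methyl]-6-[4-(methoxymethoxy)phenyl]-2-{[4-(methoxymethoxy)phenyl]ethynyl}phenyl}bis[4-(methoxymethoxy)phenyl]methanol, via 4-(methoxymethoxy)phenyllithium 19 (not isolated)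
Conditions: 16 (2.2 equiv), n-BuLi (2.1 equiv), THF, −78 °C; then 18, −78 to −40 °C; then H2O at −40 °C; crude product used directly
Reagents that add atoms: none
Why: iodine–lithium exchange followed by 1,2-addition of the aryllithium to a non-enolisable diaryl ketone, with a cold quench so that the tertiary lithium alkoxide does not add to the neighbouring alkyne.

Step 13
Reactants: 20 {3-[(tert-butyldimethylsilyloxy)methyl]-6-[4-(methoxymethoxy)phenyl]-2-{[4-(methoxymethoxy)phenyl]ethynyl}phenyl}bis[4-(methoxymethoxy)phenyl]methanol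
Product: 22 selaginellin, via fully deprotected triaryl carbinol 21 (not isolated)
Conditions: HCl (1.25 M in MeOH), THF, 45 °C; then aq. NaHCO3
Reagents that add atoms: none
Why: acid-catalysed acetal exchange and silyl ether methanolysis free the four phenols and the CH2OH group, and the bis(4-hydroxyphenyl)carbinol ionises and loses water (fuchsone formation) to give the quinone methide, with no geometric issue because the two 4-oxyaryl groups on C7 are equivalent.

**Compound list**

1 | 4-hydroxybenzaldehyde | O=Cc1ccc(O)cc1 | starting material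
2 | 4-(methoxymethoxy)benzaldehyde | COCOc1ccc(C=O)cc1 | intermediate
3 | 1-ethynyl-4-(methoxymethoxy)benzene | COCOc1ccc(C#C)cc1 | intermediate
4 | lithium [4-(methoxymethoxy)phenyl]acetylide | [Li]C#Cc1ccc(OCOC)cc1 | intermediate
5 | (±)-1,3-bis[4-(methoxymethoxy)phenyl]prop-2-yn-1-ol (racemate, one enantiomer drawn) | COCOc1ccc(C#C[C@H](O)c2ccc(OCOC)cc2)cc1 | intermediate
6 | tert-butyldimethyl(prop-2-yn-1-yloxy)silane | C#CCO[Si](C)(C)C(C)(C)C | starting material
7 | lithium 3-[(tert-butyldimethylsilyl)oxy]prop-1-yn-1-ide | [Li]C#CCO[Si](C)(C)C(C)(C)C | intermediate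
8 | 4-[(tert-butyldimethylsilyl)oxy]but-2-ynoic acid | OC(=O)C#CCO[Si](C)(C)C(C)(C)C | intermediate
9 | (±)-1,3-bis[4-(methoxymethoxy)phenyl]prop-2-yn-1-yl 4-[(tert-butyldimethylsilyl)oxy]but-2-ynoate (racemate, one enantiomer drawn) | COCOc1ccc(C#C[C@H](OC(=O)C#CCO[Si](C)(C)C(C)(C)C)c2ccc(OCOC)cc2)cc1 | intermediate
10 | acetylene | C#C | starting material
11 | (±)-7-[(tert-butyldimethylsilyloxy)methyl]-3,4-bis[4-(methoxymethoxy)phenyl]isobenzofuran-1(3H)-one (racemate, one enantiomer drawn) | O=C1O[C@H](c2ccc(OCOC)cc2)c2c(-c3ccc(OCOC)cc3)ccc(CO[Si](C)(C)C(C)(C)C)c12 | intermediate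
12 | 7-[(tert-butyldimethylsilyloxy)methyl]-3,4-bis[4-(methoxymethoxy)phenyl]-1,3-dihydroisobenzofuran-1-ol (racemic at the aryl-bearing ring carbon, epimeric mixture at the hemiacetal carbon) | OC1O[C@H](c2ccc(OCOC)cc2)c2c(-c3ccc(OCOC)cc3)ccc(CO[Si](C)(C)C(C)(C)C)c12 | intermediate
13 | (±)-6-[(tert-butyldimethylsilyloxy)methyl]-2-{hydroxy[4-(methoxymethoxy)phenyl]methyl}-3-[4-(methoxymethoxy)phenyl]benzaldehyde (racemate, one enantiomer drawn) | O=Cc1c(CO[Si](C)(C)C(C)(C)C)ccc(-c2ccc(OCOC)cc2)c1[C@H](O)c1ccc(OCOC)cc1 | intermediate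
14 | (±)-{3-[(tert-butyldimethylsilyloxy)methyl]-2-ethynyl-6-[4-(methoxymethoxy)phenyl]phenyl}[4-(methoxymethoxy)phenyl]methanol (racemate, one enantiomer drawn) | C#Cc1c(CO[Si](C)(C)C(C)(C)C)ccc(-c2ccc(OCOC)cc2)c1[C@H](O)c1ccc(OCOC)cc1 | intermediate
15 | 4-iodophenol | Oc1ccc(I)cc1 | starting material
16 | 1-iodo-4-(methoxymethoxy)benzene | COCOc1ccc(I)cc1 | intermediate
17 | (±)-{3-[(tert-butyldimethylsilyloxy)methyl]-6-[4-(methoxymethoxy)phenyl]-2-{[4-(methoxymethoxy)phenyl]ethynyl}phenyl}[4-(methoxymethoxy)phenyl]methanol (racemate, one enantiomer drawn) | COCOc1ccc(cc1)C#Cc1c(CO[Si](C)(C)C(C)(C)C)ccc(-c2ccc(OCOC)cc2)c1[C@H](O)c1ccc(OCOC)cc1 | intermediate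
18 | {3-[(tert-butyldimethylsilyloxy)methyl]-6-[4-(methoxymethoxy)phenyl]-2-{[4-(methoxymethoxy)phenyl]ethynyl}phenyl}[4-(methoxymethoxy)phenyl]methanone | COCOc1ccc(cc1)C#Cc1c(CO[Si](C)(C)C(C)(C)C)ccc(-c2ccc(OCOC)cc2)c1C(=O)c1ccc(OCOC)cc1 | intermediate
19 | 4-(methoxymethoxy)phenyllithium | [Li]c1ccc(OCOC)cc1 | intermediate
20 | {3-[(tert-butyldimethylsilyloxy)methyl]-6-[4-(methoxymethoxy)phenyl]-2-{[4-(methoxymethoxy)phenyl]ethynyl}phenyl}bis[4-(methoxymethoxy)phenyl]methanol | COCOc1ccc(cc1)C#Cc1c(CO[Si](C)(C)C(C)(C)C)ccc(-c2ccc(OCOC)cc2)c1C(O)(c1ccc(OCOC)cc1)c1ccc(OCOC)cc1 | intermediate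
21 | {3-(hydroxymethyl)-6-(4-hydroxyphenyl)-2-[(4-hydroxyphenyl)ethynyl]phenyl}bis(4-hydroxyphenyl)methanol | Oc1ccc(cc1)C#Cc1c(CO)ccc(-c2ccc(O)cc2)c1C(O)(c1ccc(O)cc1)c1ccc(O)cc1 | intermediate
22 | selaginellin | O=C1C=CC(=C(c2ccc(O)cc2)c2c(-c3ccc(O)cc3)ccc(CO)c2C#Cc2ccc(O)cc2)C=C1 | target

**Step count**

Total step count: 13. Longest linear sequence: 11 steps (steps 1, 2, 3, 5, 6, 7, 8, 10, 11, 12 and 13, from 1 to 22).

**Steps most likely to fail**

Step 6. The diyne may couple with itself faster than the rhodacycle is captured by dissolved acetylene. The first cyclisation may also be slow because the ester prefers its s-trans conformer, which gives the rhodium catalyst time to ionise the doubly activated propargylic ester. The fallback sets out from diyne 9 and replaces the gaseous alkyne by vinyl acetate, a liquid two-carbon partner that can be used in large excess, with [Rh(cod)2]BF4 and rac-BINAP in CH2Cl2 at rt. An alkyne–alkyne–alkene cycloaddition should give the acetoxycyclohexadiene F1 (mixture of isomers), which aromatises in the flask by loss of acetic acid. The route is rejoined at phthalide 11.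

Step 8. The lactol may stay closed, so that homologation is slow and the basic methanol has time to cause alkoxide addition to the new alkyne or loss of the silyl group. The fallback sets out from phthalide 11 and avoids the hemiacetal. LiAlH4 in THF at 0 °C should give the diol F2. A Swern oxidation ((COCl)2, DMSO, Et3N, CH2Cl2, −78 °C), in which both hydroxyls are activated before base is added so that no lactol can form, gives the keto aldehyde F3. The Ohira–Bestmann reagent with K2CO3 in MeOH then homologates only the aldehyde, the hindered diaryl ketone being inert under these conditions, to give the ethynyl ketone F4. Sonogashira coupling of F4 with 16 (PdCl2(PPh3)2, CuI, Et3N) gives ketone 18, where the route is rejoined with the same number of operations.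

Step 12. Addition to the doubly ortho-substituted ketone may stop short, or the tertiary lithium alkoxide may add to the neighbouring alkyne in a 5-exo-dig ring closure before the quench. The fallback sets out from benzhydrol 17 and brings in the fourth aryl group as a nucleophile under acid. Catalytic TsOH with excess phenol in CH2Cl2 at 0 °C should ionise the carbinol to the 4-alkoxybenzhydryl cation, which phenol captures at its para position (Friedel–Crafts alkylation) to give the protected triarylmethane F5. Methanolic HCl then removes the acetal and silyl groups to give the leuco triarylmethane F6. DDQ (1 equiv, dioxane, rt) dehydrogenates the 4-hydroxyphenyl-substituted methine to the quinone methide, so the route is rejoined at the target 22.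

**Further compounds**

F1 | step 6 | 5-acetoxy-7-[(tert-butyldimethylsilyloxy)methyl]-3,4-bis[4-(methoxymethoxy)phenyl]-5,6-dihydroisobenzofuran-1(3H)-one (mixture of regio- and stereoisomers, stereocentres not defined) | O=C1OC(c2ccc(OCOC)cc2)C2=C(c3ccc(OCOC)cc3)C(OC(C)=O)CC(CO[Si](C)(C)C(C)(C)C)=C12
F2 | step 8 | (±)-{3-[(tert-butyldimethylsilyloxy)methyl]-2-(hydroxymethyl)-6-[4-(methoxymethoxy)phenyl]phenyl}[4-(methoxymethoxy)phenyl]methanol (racemate, one enantiomer drawn) | OCc1c(CO[Si](C)(C)C(C)(C)C)ccc(-c2ccc(OCOC)cc2)c1[C@H](O)c1ccc(OCOC)cc1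
F3 | step 8 | 6-[(tert-butyldimethylsilyloxy)methyl]-2-[4-(methoxymethoxy)benzoyl]-3-[4-(methoxymethoxy)phenyl]benzaldehyde | O=Cc1c(CO[Si](C)(C)C(C)(C)C)ccc(-c2ccc(OCOC)cc2)c1C(=O)c1ccc(OCOC)cc1
F4 | step 8 | {3-[(tert-butyldimethylsilyloxy)methyl]-2-ethynyl-6-[4-(methoxymethoxy)phenyl]phenyl}[4-(methoxymethoxy)phenyl]methanone | C#Cc1c(CO[Si](C)(C)C(C)(C)C)ccc(-c2ccc(OCOC)cc2)c1C(=O)c1ccc(OCOC)cc1
F5 | step 12 | (±)-4-{{3-[(tert-butyldimethylsilyloxy)methyl]-6-[4-(methoxymethoxy)phenyl]-2-{[4-(methoxymethoxy)phenyl]ethynyl}phenyl}[4-(methoxymethoxy)phenyl]methyl}phenol (racemate, one enantiomer drawn) | COCOc1ccc(cc1)C#Cc1c(CO[Si](C)(C)C(C)(C)C)ccc(-c2ccc(OCOC)cc2)c1[C@H](c1ccc(OCOC)cc1)c1ccc(O)cc1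
F6 | step 12 | 4,4'-{{3-(hydroxymethyl)-6-(4-hydroxyphenyl)-2-[(4-hydroxyphenyl)ethynyl]phenyl}methylene}diphenol | Oc1ccc(cc1)C#Cc1c(CO)ccc(-c2ccc(O)cc2)c1C(c1ccc(O)cc1)c1ccc(O)cc1
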